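**Plan**
- Retrosynthetic cuts, in order: the lactam N–C15 and C13=C14 bonds (α-amino ketone plus Ph3P=C=C=O), the C16–N bond (azide on a methyl ketone), the C6–O and C9–O bonds (back to a ring B 6,8-diene), the C8=C9 alkene (back to a C8–O bond), then C4–C5 and C9–C10.
- Enabling feature: C1–C13 and C16–C20 of the target lie in order along (5E,9E)-farnesylacetone. Its three trisubstituted alkenes are spaced for rings A and B, and the C13 carbonyl oxygen sits six atoms from C8, so it can end the cascade as a temporary dihydropyran.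
- Forward: rings A, B and the pyran form together in step 1. The pyran is then opened and eliminated to the C8=C9 alkene, C16 is aminated and C13 masked. Ring B is oxidised via the 7-ketone, the 6,8-diene and the 6α,9α-endoperoxide, and the lactam ring is closed last.
- Stereochemistry: C5 and C10 come from face-selective protonation by a chiral acid and chair–chair folding; C9 from α-face singlet oxygen; C8 from axial protonation in a dissolving-metal reduction; C6 from α-face hydride delivery.

Key step: step 1

Assumption: the (R)-configured BINOL monoether–SnCl4 acid is taken to deliver the (5S,10S) series, by analogy with its behaviour toward hydroxyl-terminated polyprenoids; if the sense is opposite, the (S)-acid is used with nothing else changed.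
Remark: labdane numbering is used throughout; ketols 3 and 20 are drawn open-chain although each equilibrates with its cyclic hemiketal.

**Route**

Step 1
Reactants: 1 (5E,9E)-farnesylacetone
Product: 2 sclareol oxide (8α,13-epoxy-14,15-dinorlabd-12-ene)
Conditions: (R)-2-(2-fluorobenzyloxy)-2'-hydroxy-1,1'-binaphthyl·SnCl4 (2 equiv), toluene, −78 °C; then CF3CO2H·SnCl4, −78 °C; Et3N quench
Reagents that add atoms: none
Why: Proposed new method: the phenolic proton of the BINOL monoether, acidified by SnCl4, is transferred to one enantioface of the terminal alkene at C3; the C4 cation is attacked by C5 and the C10 cation by C9 through a chair–chair fold, the carbonyl oxygen traps the C8 cation and the cyclic oxocarbenium ion loses H12 to give the enol ether, the closest known reactions being the enantioselective cyclisation of hydroxyl- and aryl-terminated polyprenoids by this class of chiral acid and the racemic strong-acid cyclisation of farnesylacetone to sclareol oxide, so that only the pairing of the chiral acid with a ketone terminator is untested. Ring A closes 6-endo-trig (C4–C5), ring B closes 6-endo-trig (C9–C10) and the dihydropyran closes by O–C8 bond formation with the C13=O bond inside the new six-membered ring. C5 and C10 (trans fusion) arise from anti addition across the E C5=C10 alkene in a chair, C9 (β side chain) and C8 (equatorial α C–O, axial β methyl) from anti addition across the E C8=C9 alkene, and the absolute configuration of all four from the face of C3 that the chiral acid protonates. The step needs enantioface selection at an unfunctionalised alkene and oxygen capture in preference to proton loss: the first rests on the chiral proton donor at −78 °C, the second on the six-membered reach of the C11–C12 tether, the second equivalent of acid compensates for SnCl4 bound by the ketone, and the achiral acid after-treatment returns monocyclic or alkene-terminated material to the C8 cation.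

Step 2
Reactants: 2 sclareol oxide
Product: 3 8α-hydroxy-14,15-dinorlabdan-13-one
Conditions: 0.5 M HCl, THF–H2O, 0 °C → rt
Reagents that add atoms: water, O
Why: Acid-catalysed enol ether hydrolysis: protonation at C12, addition of water at C13 and opening of the hemiketal should give the ketol without touching C8.

Step 3
Reactants: 3 8α-hydroxy-14,15-dinorlabdan-13-one
Product: 4 14,15-dinorlabd-8-en-13-one
Conditions: PPh3, I2, CH2Cl2, rt
Reagents that add atoms: none
Why: Dehydration of a tertiary alcohol by the PPh3–I2 couple: the alkoxyphosphonium ion ionises at C8 and loses H9 to give the tetrasubstituted C8=C9 alkene, the most substituted isomer, which also removes the C8 and C9 stereocentres that are no longer needed.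

Step 4
Reactants: 4 14,15-dinorlabd-8-en-13-one
Product: 6 16-bromo-14,15-dinorlabd-8-en-13-one, via trimethylsilyl enol ether 5 (not isolated)
Conditions: LiN(iPr)2, Me3SiCl, THF, −78 °C; then NBS, THF, −78 → 0 °C
Reagents that add atoms: chlorotrimethylsilane (in 5 only), C[Si](C)(C)Cl; N-bromosuccinimide, O=C1CCC(=O)N1Br
Why: Kinetic deprotonation with in situ silylation should give the less substituted enol silane at the C16 methyl, and electrophilic bromination of a silyl enol ether by NBS is far faster than attack on the hindered tetrasubstituted alkene.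

Step 5
Reactants: 6 16-bromo-14,15-dinorlabd-8-en-13-one
Product: 7 16-azido-14,15-dinorlabd-8-en-13-one
Conditions: NaN3, DMF, 0 °C → rt
Reagents that add atoms: sodium azide, [Na+].[N-]=[N+]=[N-]
Why: SN2 displacement of a primary α-keto bromide by azide, which is fast at this activated carbon.

Step 6
Reactants: 7 16-azido-14,15-dinorlabd-8-en-13-one
Product: 8 16-azido-13,13-ethylenedioxy-14,15-dinorlabd-8-ene
Conditions: HOCH2CH2OH, TsOH·H2O (cat.), benzene, reflux, Dean–Stark
Reagents that add atoms: ethylene glycol, OCCO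
Why: Acid-catalysed ketalisation with azeotropic removal of water masks C13 before a second ketone is introduced at C7.

Step 7
Reactants: 8 16-azido-13,13-ethylenedioxy-14,15-dinorlabd-8-ene
Product: 10 tert-butyl N-(13,13-ethylenedioxy-14,15-dinorlabd-8-en-16-yl)carbamate, via primary amine 9 (not isolated)
Conditions: PPh3, THF–H2O, 50 °C; then Boc2O, rt
Reagents that add atoms: di-tert-butyl dicarbonate, CC(C)(C)OC(=O)OC(=O)OC(C)(C)C
Why: Staudinger reduction of the azide followed by carbamate formation on the primary amine, which as a β,β-dialkoxy amine cannot self-condense.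

Step 8
Reactants: 10 tert-butyl N-(13,13-ethylenedioxy-14,15-dinorlabd-8-en-16-yl)carbamate
Product: 11 tert-butyl N-(13,13-ethylenedioxy-7-oxo-14,15-dinorlabd-8-en-16-yl)carbamate
Conditions: CrO3, 3,5-dimethylpyrazole, CH2Cl2, −20 °C
Reagents that add atoms: chromium trioxide, O=[Cr](=O)=O
Why: Chromium-mediated allylic C–H oxidation of the tetrasubstituted cycloalkene at the ring methylene C7, the most accessible allylic position, should give the conjugated 8-en-7-one in preference to attack at C11 or C17.

Step 9
Reactants: 11 tert-butyl N-(13,13-ethylenedioxy-7-oxo-14,15-dinorlabd-8-en-16-yl)carbamate; 12 p-toluenesulfonyl hydrazide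
Product: 13 7-tosylhydrazone of 11
Conditions: PPTS (cat.), 4 Å molecular sieves, THF, 60 °C
Reagents that add atoms: p-toluenesulfonyl hydrazide (12), Cc1ccc(cc1)S(=O)(=O)NN
Why: Condensation of the enone carbonyl with the sulfonyl hydrazide gives the tosylhydrazone at the only free ketone, C13 being a ketal.

Step 10
Reactants: 13 7-tosylhydrazone of 11
Product: 14 tert-butyl N-(13,13-ethylenedioxy-14,15-dinorlabda-6,8-dien-16-yl)carbamate
Conditions: LiN(iPr)2 (4 equiv), THF, −78 °C → rt
Reagents that add atoms: none
Why: Shapiro reaction of an α,β-unsaturated tosylhydrazone: deprotonation at N and at the α′ carbon C6, loss of sulfinate and N2 and protonation should place the new alkene at C6=C7 in conjugation with C8=C9.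

Step 11
Reactants: 14 tert-butyl N-(13,13-ethylenedioxy-14,15-dinorlabda-6,8-dien-16-yl)carbamate
Product: 16 tert-butyl N-(13,13-ethylenedioxy-9α-hydroxy-6-oxo-14,15-dinorlabd-7-en-16-yl)carbamate, via 6α,9α-endoperoxide 15 (not isolated)
Conditions: O2, tetraphenylporphyrin (cat.), visible light, CH2Cl2, −30 °C; then DBU, 0 °C → rt
Reagents that add atoms: oxygen, O=O
Why: [4+2] cycloaddition of singlet oxygen to the cisoid ring B diene from the α face, anti to the axial C10 methyl, sets C9 (α oxygen, β side chain), and Kornblum–DeLaMare rearrangement by removal of H6 gives the C6 ketone and the free 9α-hydroxyl.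

Step 12
Reactants: 16 tert-butyl N-(13,13-ethylenedioxy-9α-hydroxy-6-oxo-14,15-dinorlabd-7-en-16-yl)carbamate
Product: 17 tert-butyl N-(13,13-ethylenedioxy-9α-hydroxy-8α-methyl-6-oxo-14,15-dinorlabdan-16-yl)carbamate (8β-H)
Conditions: Li, NH3 (l), THF, t-BuOH (1 equiv), −78 °C; isoprene then NH4Cl
Reagents that add atoms: none
Why: Dissolving-metal conjugate reduction of the enone: the C8 carbanion is protonated axially from the β face, in overlap with the enolate π system, giving the equatorial 8α-methyl (also the more stable epimer), while the ketone stays protected as its enolate until the quench.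

Step 13
Reactants: 17 tert-butyl N-(13,13-ethylenedioxy-9α-hydroxy-8α-methyl-6-oxo-14,15-dinorlabdan-16-yl)carbamate
Product: 18 tert-butyl N-(13,13-ethylenedioxy-6β,9α-dihydroxy-8α-methyl-14,15-dinorlabdan-16-yl)carbamate
Conditions: NaBH4, MeOH, 0 °C
Reagents that add atoms: none
Why: Substrate-controlled carbonyl reduction: hydride should add to C6 from the α face because the β face is blocked by the syn-axial methyls on C4 and C10, giving the axial 6β-alcohol.

Step 14
Reactants: 18 tert-butyl N-(13,13-ethylenedioxy-6β,9α-dihydroxy-8α-methyl-14,15-dinorlabdan-16-yl)carbamate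
Product: 19 6β-acetate of 18
Conditions: Ac2O, DMAP, pyridine, rt → 40 °C
Reagents that add atoms: acetic anhydride, CC(=O)OC(C)=O
Why: DMAP-catalysed acetylation of the secondary 6β-alcohol; the tertiary 9α-alcohol and the carbamate N–H should not compete under these conditions.

Step 15
Reactants: 19 6β-acetate of 18
Product: 20 16-amino-6β-acetoxy-9α-hydroxy-8α-methyl-14,15-dinorlabdan-13-one hydrochloride
Conditions: 3 M HCl (aq), THF, rt; evaporate
Reagents that add atoms: water, O; hydrogen chloride, Cl
Why: Acetal hydrolysis and carbamate acidolysis in one operation; the amine is held as its hydrochloride so that the α-amino ketone cannot dimerise, and the hindered acetate should survive.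

Step 16
Reactants: 20 16-amino-6β-acetoxy-9α-hydroxy-8α-methyl-14,15-dinorlabdan-13-one hydrochloride; 21 (triphenylphosphoranylidene)ketene
Product: 23 target CNP0546323.1, via N-acyl phosphorus ylide 22 (not isolated)
Conditions: Et3N (1 equiv), THF, 60 °C
Reagents that add atoms: (triphenylphosphoranylidene)ketene (21), O=C=C=P(c1ccccc1)(c1ccccc1)c1ccccc1
Why: Domino addition–Wittig olefination: the liberated amine adds to the ketene C=C of the cumulated ylide to give the amide-stabilised ylide, which closes the five-membered unsaturated lactam on the C13 ketone (new C13=C14), with the tertiary 9α-hydroxyl too hindered to intercept the ketene.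

**Compound list**
1 | (5E,9E)-farnesylacetone, (5E,9E)-6,10,14-trimethylpentadeca-5,9,13-trien-2-one | CC(C)=CCC/C(C)=C/CC/C(C)=C/CCC(C)=O | starting material
2 | sclareol oxide, 8α,13-epoxy-14,15-dinorlabd-12-ene (5S,8R,9R,10S) | C1C[C@@]2(C)OC(C)=CC[C@@H]2[C@@]3(C)CCCC(C)(C)[C@H]13 | intermediate
3 | 8α-hydroxy-14,15-dinorlabdan-13-one (5S,8R,9R,10S) | C1C[C@@](C)(O)[C@H](CCC(C)=O)[C@@]2(C)CCCC(C)(C)[C@H]12 | intermediate
4 | 14,15-dinorlabd-8-en-13-one (5S,10S; 5α-H, 10β-methyl) | C1CC(C)=C(CCC(C)=O)[C@@]2(C)CCCC(C)(C)[C@H]12 | intermediate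
5 | 13-(trimethylsilyloxy)-14,15-dinorlabda-8,13(16)-diene, formed in situ | C1CC(C)=C(CCC(=C)O[Si](C)(C)C)[C@@]2(C)CCCC(C)(C)[C@H]12 | intermediate
6 | 16-bromo-14,15-dinorlabd-8-en-13-one | C1CC(C)=C(CCC(=O)CBr)[C@@]2(C)CCCC(C)(C)[C@H]12 | intermediate
7 | 16-azido-14,15-dinorlabd-8-en-13-one | C1CC(C)=C(CCC(=O)CN=[N+]=[N-])[C@@]2(C)CCCC(C)(C)[C@H]12 | intermediate
8 | 16-azido-13,13-ethylenedioxy-14,15-dinorlabd-8-ene | C1CC(C)=C(CCC3(CN=[N+]=[N-])OCCO3)[C@@]2(C)CCCC(C)(C)[C@H]12 | intermediate
9 | 16-amino-13,13-ethylenedioxy-14,15-dinorlabd-8-ene, formed in situ | C1CC(C)=C(CCC3(CN)OCCO3)[C@@]2(C)CCCC(C)(C)[C@H]12 | intermediate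
10 | tert-butyl N-(13,13-ethylenedioxy-14,15-dinorlabd-8-en-16-yl)carbamate | C1CC(C)=C(CCC3(CNC(=O)OC(C)(C)C)OCCO3)[C@@]2(C)CCCC(C)(C)[C@H]12 | intermediate
11 | tert-butyl N-(13,13-ethylenedioxy-7-oxo-14,15-dinorlabd-8-en-16-yl)carbamate | C1C(=O)C(C)=C(CCC3(CNC(=O)OC(C)(C)C)OCCO3)[C@@]2(C)CCCC(C)(C)[C@H]12 | intermediate
12 | p-toluenesulfonyl hydrazide | Cc1ccc(cc1)S(=O)(=O)NN | starting material
13 | 7-tosylhydrazone of 11 (C=N geometry not defined) | C1C(=NNS(=O)(=O)c3ccc(C)cc3)C(C)=C(CCC4(CNC(=O)OC(C)(C)C)OCCO4)[C@@]2(C)CCCC(C)(C)[C@H]12 | intermediate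
14 | tert-butyl N-(13,13-ethylenedioxy-14,15-dinorlabda-6,8-dien-16-yl)carbamate | C1=CC(C)=C(CCC3(CNC(=O)OC(C)(C)C)OCCO3)[C@@]2(C)CCCC(C)(C)[C@H]12 | intermediate
15 | 6α,9α-epidioxy-7-ene from 14 (peroxide bridge on the α face), formed in situ | O1O[C@H]2C=C(C)[C@]1(CCC4(CNC(=O)OC(C)(C)C)OCCO4)[C@@]3(C)CCCC(C)(C)[C@H]23 | intermediate
16 | tert-butyl N-(13,13-ethylenedioxy-9α-hydroxy-6-oxo-14,15-dinorlabd-7-en-16-yl)carbamate | O=C1C=C(C)[C@](O)(CCC3(CNC(=O)OC(C)(C)C)OCCO3)[C@@]2(C)CCCC(C)(C)[C@H]12 | intermediate
17 | tert-butyl N-(13,13-ethylenedioxy-9α-hydroxy-8α-methyl-6-oxo-14,15-dinorlabdan-16-yl)carbamate (8β-H) | O=C1C[C@@H](C)[C@](O)(CCC3(CNC(=O)OC(C)(C)C)OCCO3)[C@@]2(C)CCCC(C)(C)[C@H]12 | intermediate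
18 | tert-butyl N-(13,13-ethylenedioxy-6β,9α-dihydroxy-8α-methyl-14,15-dinorlabdan-16-yl)carbamate | O[C@@H]1C[C@@H](C)[C@](O)(CCC3(CNC(=O)OC(C)(C)C)OCCO3)[C@@]2(C)CCCC(C)(C)[C@H]12 | intermediate
19 | 6β-acetate of 18 (9α-hydroxyl free) | CC(=O)O[C@@H]1C[C@@H](C)[C@](O)(CCC3(CNC(=O)OC(C)(C)C)OCCO3)[C@@]2(C)CCCC(C)(C)[C@H]12 | intermediate
20 | 16-amino-6β-acetoxy-9α-hydroxy-8α-methyl-14,15-dinorlabdan-13-one hydrochloride | CC(=O)O[C@@H]1C[C@@H](C)[C@](O)(CCC(=O)C[NH3+])[C@@]2(C)CCCC(C)(C)[C@H]12.[Cl-] | intermediate
21 | (triphenylphosphoranylidene)ketene | O=C=C=P(c1ccccc1)(c1ccccc1)c1ccccc1 | starting material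
22 | N-[(triphenylphosphoranylidene)acetyl] derivative of the free amine of 20, formed in situ | CC(=O)O[C@@H]1C[C@@H](C)[C@](O)(CCC(=O)CNC(=O)C=P(c3ccccc3)(c3ccccc3)c3ccccc3)[C@@]2(C)CCCC(C)(C)[C@H]12 | intermediate
23 | CNP0546323.1, (1R,3R,4R,4aS,8aS)-4-hydroxy-3,4a,8,8-tetramethyl-4-[2-(5-oxo-2,5-dihydro-1H-pyrrol-3-yl)ethyl]decahydronaphthalen-1-yl acetate (labdane: 5S,6R,8R,9R,10S) | CC(=O)O[C@@H]1C[C@@H](C)[C@](O)(CCC2=CC(=O)NC2)[C@@]2(C)CCCC(C)(C)[C@H]12 | target

**Count**
Total steps: 16. Longest linear sequence: 16 steps (1 → 23); 12 and 21 are purchased.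

**Steps most likely to fail**

1. Step 1. The carbonyl may bind SnCl4 and weaken the chiral proton donor, so that protonation is unselective, or the cascade stops after ring A or ends by proton loss.
   Fallback (sets out from 1, returns at 3): the ketone is taken out of the cyclisation so that the chiral acid meets a terminator on which it is established. NaBH4 in MeOH should reduce 1 to (5E,9E)-6,10,14-trimethylpentadeca-5,9,13-trien-2-ol F1 (racemic at the carbinol carbon, which is later oxidised). The same chiral acid should then effect the hydroxyl-terminated bicyclisation to 8α,13-epoxy-14,15-dinorlabdane F2. Oxidation of the ether methine C13–H with RuCl3 (cat.)/NaIO4 in CCl4–MeCN–H2O should give the hemiketal, which is ketol 3.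

2. Step 3. The C8 cation may be recaptured by the carbonyl oxygen (return to the oxocarbenium ion of 2), or may lose a proton toward C7 or C17 to give less substituted alkenes.
   Fallback (sets out from 3, returns at 4): the carbonyl is removed before the dehydration. NaBH4 should give 14,15-dinorlabdane-8α,13-diol F3. Ac2O/pyridine should acylate only the secondary hydroxyl to give 8α-hydroxy-14,15-dinorlabdan-13-yl acetate F4. PPh3–I2 should then dehydrate the tertiary alcohol, now without a participating neighbour, to 14,15-dinorlabd-8-en-13-yl acetate F5. K2CO3/MeOH should free 14,15-dinorlabd-8-en-13-ol F6, and Swern oxidation should return ketone 4.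

3. Step 12. The 9α-oxygen may be lost by β-elimination from the C8 carbanion (reductive cleavage of the γ C–O bond), or the ketone may be over-reduced.
   Fallback (sets out from 16, returns at 18, replacing steps 12 and 13): no carbanion is generated next to the C9–O bond. Luche reduction (NaBH4, CeCl3·7H2O, MeOH, −78 °C) should deliver hydride from the α face to give tert-butyl N-(13,13-ethylenedioxy-6β,9α-dihydroxy-14,15-dinorlabd-7-en-16-yl)carbamate F7. Hydrogen-atom-transfer hydrogenation (Mn(dpm)3 cat., PhSiH3, t-BuOOH, i-PrOH, rt) should then add H to C7 and reduce the tertiary C8 radical to the more stable equatorial 8α-methyl epimer, which is 18.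

**Further compounds**
F1 | step 1 | (5E,9E)-6,10,14-trimethylpentadeca-5,9,13-trien-2-ol | CC(C)=CCC/C(C)=C/CC/C(C)=C/CCC(C)O
F2 | step 1 | 8α,13-epoxy-14,15-dinorlabdane (C13 epimers) | C1C[C@@]2(C)OC(C)CC[C@@H]2[C@@]3(C)CCCC(C)(C)[C@H]13
F3 | step 3 | 14,15-dinorlabdane-8α,13-diol (C13 epimers) | C1C[C@@](C)(O)[C@H](CCC(C)O)[C@@]2(C)CCCC(C)(C)[C@H]12
F4 | step 3 | 8α-hydroxy-14,15-dinorlabdan-13-yl acetate | C1C[C@@](C)(O)[C@H](CCC(C)OC(C)=O)[C@@]2(C)CCCC(C)(C)[C@H]12
F5 | step 3 | 14,15-dinorlabd-8-en-13-yl acetate | C1CC(C)=C(CCC(C)OC(C)=O)[C@@]2(C)CCCC(C)(C)[C@H]12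
F6 | step 3 | 14,15-dinorlabd-8-en-13-ol | C1CC(C)=C(CCC(C)O)[C@@]2(C)CCCC(C)(C)[C@H]12
F7 | step 12 | tert-butyl N-(13,13-ethylenedioxy-6β,9α-dihydroxy-14,15-dinorlabd-7-en-16-yl)carbamate | O[C@@H]1C=C(C)[C@](O)(CCC3(CNC(=O)OC(C)(C)C)OCCO3)[C@@]2(C)CCCC(C)(C)[C@H]12
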